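The route rests on cutting the glycerol unit at C1–OAc and C2–O(acyl). The pattern of an acetate on C1, the terpenoid ester on C2 and a free hydroxyl on C3 is the footprint of a 1,3-dioxolan-2-ylium ring bridging O1 and O2 that acetate has opened at C1; such a ring forms when the carbonyl oxygen of a glycidyl ester opens its own oxirane ring (C2–C3–O) at C2. A single operation therefore shifts the acyl group from O1 to O2, inverts C2, installs the acetate and leaves O3 silylated. The precursor is the (R)-glycidyl ester of (E)-β-monocyclofarnesic acid, assembled from dihydro-β-ionone, triethyl phosphonoacetate and (S)-glycidol.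

Key step: step 4

Remark on the chemistry: the C2 descriptor reads S in 7, R in 8, 10 and 11, and S in 12. Only step 4 inverts the centre; the other changes come from the CIP ranking of the two CH2O arms.

Step 1
Reactants: 1 dihydro-β-ionone [4-(2,6,6-trimethylcyclohex-1-en-1-yl)butan-2-one]; 2 triethyl phosphonoacetate
Product: 4 ethyl (E)-3-methyl-5-(2,6,6-trimethylcyclohex-1-en-1-yl)pent-2-enoate, via sodium phosphonate carbanion 3 (not isolated)
Conditions: NaH, THF, 0 °C; then 1, reflux; E isomer separated from Z on silica
Reagents that add atoms: none
Why: Horner–Wadsworth–Emmons olefination of a methyl ketone with the stabilised anion 3 should favour the E enoate, in which the ester lies trans to the larger homocyclogeranyl chain, because the addition is reversible and the less crowded oxaphosphetane collapses faster.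

Step 2
Reactants: 4 ethyl (E)-3-methyl-5-(2,6,6-trimethylcyclohex-1-en-1-yl)pent-2-enoate
Product: 6 (E)-3-methyl-5-(2,6,6-trimethylcyclohex-1-en-1-yl)pent-2-enoic acid, via potassium carboxylate 5 (not isolated)
Conditions: KOH, EtOH/H2O, 70 °C; then cold 1 M HCl to pH 3
Reagents that add atoms: potassium hydroxide, [K+].[OH-]
Why: Saponification (acyl–oxygen ester hydrolysis) gives carboxylate 5, which should keep its E geometry under base, and brief cold acidification releases acid 6 without touching the tetrasubstituted ring alkene.

Step 3
Reactants: 6 (E)-3-methyl-5-(2,6,6-trimethylcyclohex-1-en-1-yl)pent-2-enoic acid; 7 (S)-glycidol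
Product: 8 (R)-oxiran-2-ylmethyl (E)-3-methyl-5-(2,6,6-trimethylcyclohex-1-en-1-yl)pent-2-enoate
Conditions: N,N′-dicyclohexylcarbodiimide, 4-(dimethylamino)pyridine (5 mol%), CH2Cl2, 0 °C to rt
Reagents that add atoms: none
Why: Steglich esterification passes the carbodiimide-activated acid through the acylpyridinium to the primary hydroxyl of 7, so no bond at the oxirane C2 is involved and the configuration is carried over unchanged.

Step 4
Reactants: 8 (R)-oxiran-2-ylmethyl (E)-3-methyl-5-(2,6,6-trimethylcyclohex-1-en-1-yl)pent-2-enoate; 9 trimethylsilyl acetate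
Product: 11 (R)-1-acetoxy-3-[(trimethylsilyl)oxy]propan-2-yl (E)-3-methyl-5-(2,6,6-trimethylcyclohex-1-en-1-yl)pent-2-enoate, via dioxolanylium triflate 10 (not isolated)
Conditions: 9 (3 equiv), Me3SiOSO2CF3 (10 mol%), 2,6-di-tert-butyl-4-methylpyridine (20 mol%), CH2Cl2, slow addition of 8 at −78 °C, then −20 °C; Et3N, cold pH 7 buffer; crude 11 carried on
Reagents that add atoms: trimethylsilyl trifluoromethanesulfonate, C[Si](C)(C)OS(=O)(=O)C(F)(F)F (catalytic; its Me3Si group goes to O3 and is replaced from 9)
Why: Proposed new method: Me3SiOSO2CF3 silylates the oxirane oxygen of 8, the ester carbonyl oxygen attacks C2 from the rear in a 5-exo-tet closure to give the 1,3-dioxolan-2-ylium triflate 10 with O3 already capped as its Me3Si ether, and the carbonyl oxygen of 9 then opens that ring by SN2 attack at the primary C1, which leaves the enoyl group on O2, puts the acetate on C1 and hands Me3Si back to triflate. The closest known reaction types are the Lewis-acid rearrangement of epoxy esters to orthoesters, which runs through the same kind of cation, and the Prévost-type opening of dioxolanylium ions by carboxylate at a ring carbon; their union with a silyl acetate as the terminating nucleophile is the untested part. The only ring closed is the transient dioxolanylium ring (5-exo-tet), which is opened again in the same flask, so the product is acyclic at glycerol. The stereocentre C2 is set by stereospecific inversion of the chiral-pool oxirane carbon, and C1 is not stereogenic, so its later SN2 opening cannot affect the configuration. The step needs C2 over C3 in the oxirane opening, which the tethered carbonyl secures through its five-membered transition state against the weakly nucleophilic external silyl ester, and C1 over C2 in the acetate step, which the primary-versus-secondary SN2 preference secures while addition at the cationic carbon stays reversible. Silylated O3, the hindered pyridine that removes CF3SO3H, inverse addition and low temperature are relied on to suppress orthoester formation through O3, oligomerisation and E/Z drift of the conjugated cation.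

Step 5
Reactants: 11 (R)-1-acetoxy-3-[(trimethylsilyl)oxy]propan-2-yl (E)-3-methyl-5-(2,6,6-trimethylcyclohex-1-en-1-yl)pent-2-enoate
Product: 12 (S)-1-acetoxy-3-hydroxypropan-2-yl (E)-3-methyl-5-(2,6,6-trimethylcyclohex-1-en-1-yl)pent-2-enoate
Conditions: 10% aq. citric acid (C6H8O7), THF, 0 °C, 15 min; rapid cold chromatography on boric acid-treated silica
Reagents that add atoms: none
Why: Acid-catalysed hydrolysis cleaves a primary trimethylsilyl ether far faster than either ester, and the mild pH, low temperature and short contact time should keep acyl migration to the freed O3 negligible.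

Compound list
1 | dihydro-β-ionone, 4-(2,6,6-trimethylcyclohex-1-en-1-yl)butan-2-one | CC(=O)CCC1=C(C)CCCC1(C)C | starting material
2 | triethyl phosphonoacetate | CCOC(=O)CP(=O)(OCC)OCC | starting material
3 | sodium salt of the triethyl phosphonoacetate carbanion | CCOC(=O)[CH-]P(=O)(OCC)OCC.[Na+] | intermediate
4 | ethyl (E)-3-methyl-5-(2,6,6-trimethylcyclohex-1-en-1-yl)pent-2-enoate | CCOC(=O)/C=C(\C)CCC1=C(C)CCCC1(C)C | intermediate
5 | potassium (E)-3-methyl-5-(2,6,6-trimethylcyclohex-1-en-1-yl)pent-2-enoate | [K+].[O-]C(=O)/C=C(\C)CCC1=C(C)CCCC1(C)C | intermediate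
6 | (E)-3-methyl-5-(2,6,6-trimethylcyclohex-1-en-1-yl)pent-2-enoic acid (β-monocyclofarnesic acid) | OC(=O)/C=C(\C)CCC1=C(C)CCCC1(C)C | intermediate
7 | (S)-glycidol, (S)-oxiran-2-ylmethanol | OC[C@H]1CO1 | starting material
8 | (R)-oxiran-2-ylmethyl (E)-3-methyl-5-(2,6,6-trimethylcyclohex-1-en-1-yl)pent-2-enoate | O=C(OC[C@@H]1OC1)/C=C(\C)CCC1=C(C)CCCC1(C)C | intermediate
9 | trimethylsilyl acetate | CC(=O)O[Si](C)(C)C | starting material
10 | (R)-2-[(E)-2-methyl-4-(2,6,6-trimethylcyclohex-1-en-1-yl)but-1-en-1-yl]-4-{[(trimethylsilyl)oxy]methyl}-1,3-dioxolan-2-ylium trifluoromethanesulfonate | C[Si](C)(C)OC[C@H]1COC(=[O+]1)/C=C(\C)CCC2=C(C)CCCC2(C)C.[O-]S(=O)(=O)C(F)(F)F | intermediate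
11 | (R)-1-acetoxy-3-[(trimethylsilyl)oxy]propan-2-yl (E)-3-methyl-5-(2,6,6-trimethylcyclohex-1-en-1-yl)pent-2-enoate | CC(=O)OC[C@H](CO[Si](C)(C)C)OC(=O)/C=C(\C)CCC1=C(C)CCCC1(C)C | intermediate
12 | (S)-1-acetoxy-3-hydroxypropan-2-yl (E)-3-methyl-5-(2,6,6-trimethylcyclohex-1-en-1-yl)pent-2-enoate (1-O-acetyl-2-O-acyl-sn-glycerol) | CC(=O)OC[C@H](CO)OC(=O)/C=C(\C)CCC1=C(C)CCCC1(C)C | target

Total step count: 5. Longest linear sequence: 5 steps (1 → 4 → 6 → 8 → 11 → 12).

Steps most likely to fail

Step 4. The relay may lose control at several points. External acetate or triflate may open the activated oxirane at C3 before the tethered carbonyl reaches C2. The silylated O3 may add to the cationic carbon and pass through a symmetric bicyclic orthoester, which would erode the configuration at C2 and move the acyl group. The cation may also start oligomerisation of unreacted oxirane or isomerise the enoate. The fallback uses only known reactions, sets out from 7 and 6 and comes back at 12. Williamson etherification of 7 (NaH, 4-methoxybenzyl chloride, tetrabutylammonium iodide, THF; the degenerate Payne rearrangement of glycidol does not racemise) should give (R)-4-methoxybenzyl glycidyl ether F1. Opening of F1 by acetate at the terminal carbon (CsO2CCH3, AcOH, DMF, 60 °C) should give 1-O-acetyl-3-O-(4-methoxybenzyl)-sn-glycerol F2 with C2 retained. Steglich esterification of the secondary hydroxyl of F2 with acid 6 should give the protected diester F3. Oxidative removal of the benzyl ether with 2,3-dichloro-5,6-dicyano-1,4-benzoquinone (CH2Cl2, pH 7 buffer, 0 °C) then gives 12. Here the two CH2 arms of glycidol exchange roles and C2 is retained, which leads to the same enantiomer as the main route.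

Step 5. The enoyl group may migrate from O2 to the freed O3, or the acetyl group from O1 to O3, during acidic unmasking of crude material or on silica. The fallback sets out from 8 and comes back at 12. The relay of step 4 is run with triethylsilyl acetate and Et3SiOSO2CF3 in place of the trimethylsilyl reagents, which should give the 3-O-triethylsilyl ether F4. This ether should survive chromatography and can be purified before the hydroxyl is freed. It is then cleaved by fluoride, not by aqueous acid (HF·pyridine with excess pyridine, THF, 0 °C), to give 12.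

Step 1. Olefination of a methyl ketone may show poor E/Z selectivity, and the geometric isomers may be hard to separate. The fallback sets out from 1 and comes back at 4. Kinetic enolisation of 1 (LiN(iPr)2, THF, −78 °C) and trapping with diethyl chlorophosphate should give the enol phosphate F5. Elimination with further LiN(iPr)2 should give the terminal alkyne F6. Zirconium-catalysed methylalumination (Me3Al, (C5H5)2ZrCl2, CH2Cl2, rt) adds methyl and aluminium syn and should give the alkenylalane F7. Quenching F7 with ethyl chloroformate, with retention, gives 4 with the E geometry fixed by the carbometalation.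

Further compounds
F1 | step 4 | (R)-2-{[(4-methoxybenzyl)oxy]methyl}oxirane | COc1ccc(COC[C@H]2CO2)cc1
F2 | step 4 | (S)-2-hydroxy-3-[(4-methoxybenzyl)oxy]propyl acetate | CC(=O)OC[C@H](COCc1ccc(OC)cc1)O
F3 | step 4 | (S)-1-acetoxy-3-[(4-methoxybenzyl)oxy]propan-2-yl (E)-3-methyl-5-(2,6,6-trimethylcyclohex-1-en-1-yl)pent-2-enoate | CC(=O)OC[C@H](COCc1ccc(OC)cc1)OC(=O)/C=C(\C)CCC1=C(C)CCCC1(C)C
F4 | step 5 | (R)-1-acetoxy-3-[(triethylsilyl)oxy]propan-2-yl (E)-3-methyl-5-(2,6,6-trimethylcyclohex-1-en-1-yl)pent-2-enoate | CC(=O)OC[C@H](CO[Si](CC)(CC)CC)OC(=O)/C=C(\C)CCC1=C(C)CCCC1(C)C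
F5 | step 1 | diethyl 4-(2,6,6-trimethylcyclohex-1-en-1-yl)but-1-en-2-yl phosphate | C=C(CCC1=C(C)CCCC1(C)C)OP(=O)(OCC)OCC
F6 | step 1 | 2-(but-3-yn-1-yl)-1,3,3-trimethylcyclohex-1-ene | C#CCCC1=C(C)CCCC1(C)C
F7 | step 1 | dimethyl[(E)-2-methyl-4-(2,6,6-trimethylcyclohex-1-en-1-yl)but-1-en-1-yl]alane | C[Al](C)/C=C(\C)CCC1=C(C)CCCC1(C)C
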